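**Assumption:** the only stereocentre is the lactol (hemiacetal) carbon, (R) by CIP. It epimerises by ring–chain tautomerism, so it is carried racemic, fixed by resolution in the last step, and the product is then kept cold in acidic, alcohol-free media.

## Retrosynthetic overview

1. Target ⇐ resolution of the racemic lactol ⇐ alkylation of sodium hydrogen fumarate by the o-hydroxybenzylic chloride of rac-salazinic acid ⇐ BCl3 unmasking of a tetra-O-methyl depsidone.
2. Depsidone ⇐ lactonisation (ester C–O, seven-membered ring) ⇐ intermolecular SNAr diaryl ether between ring A aryl fluoride 26 and ring B phenol 16.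
3. Ring B ⇐ protocatechuate acetonide: two amide-directed ortho-metalations (CHO, OH), then the key C–C bond, an intermolecular phenolic Mannich reaction with Eschenmoser's salt that installs the CH2 carbon later carrying the fumarate.
4. Ring A ⇐ 3,5-difluorotoluene: formylation between the fluorines, SNAr by methoxide, bromination, Br–Li exchange/CO2.
5. Ring order: both benzene rings are bought; temporary dioxole (step 1) → phthalide lactone (step 9) → depsidone dioxepinone (step 19) → free lactol (step 20).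

## Route

**Step 1**
Reactants: 1 methyl 3,4-dihydroxybenzoate
Product: 2 methyl 2,2-dimethyl-1,3-benzodioxole-5-carboxylate
Conditions: 2,2-dimethoxypropane, TsOH·H2O (cat.), toluene, reflux, 4 Å MS in Soxhlet
Reagents that add atoms: 2,2-dimethoxypropane, COC(C)(C)OC
Why: Acid-catalysed transketalisation (acetonide formation) ties both catechol oxygens into one ring that is stable to base and organolithiums and itself directs ortho-metalation.

**Step 2**
Reactants: 2 methyl 2,2-dimethyl-1,3-benzodioxole-5-carboxylate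
Product: 3 N,N-diethyl-2,2-dimethyl-1,3-benzodioxole-5-carboxamide
Conditions: Et2NH, i-PrMgCl, THF, 0 °C; then 2, 0 °C → rt; H2O
Reagents that add atoms: diethylamine, CCNCC
Why: Bodroux-type aminolysis of the ester by the magnesium amide gives the tertiary amide needed as the strong directing group, and the ketal is inert to Grignard reagents.

**Step 3**
Reactants: 3 N,N-diethyl-2,2-dimethyl-1,3-benzodioxole-5-carboxamide
Product: 5 N,N-diethyl-4-formyl-2,2-dimethyl-1,3-benzodioxole-5-carboxamide, via aryllithium 4 (not isolated)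
Conditions: s-BuLi, TMEDA, THF, −78 °C; DMF, −78 °C → rt; H2O
Reagents that add atoms: N,N-dimethylformamide, CN(C)C=O
Why: Directed ortho-metalation removes the proton flanked by the amide and the dioxole oxygen (cooperating directing groups), and the aryllithium is formylated by DMF.

**Step 4**
Reactants: 5 N,N-diethyl-4-formyl-2,2-dimethyl-1,3-benzodioxole-5-carboxamide
Product: 6 N,N-diethyl-4-(dimethoxymethyl)-2,2-dimethyl-1,3-benzodioxole-5-carboxamide
Conditions: HC(OMe)3, MeOH, TsOH·H2O (2 mol %), rt; Et3N quench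
Reagents that add atoms: trimethyl orthoformate, COC(OC)OC
Why: Acetalisation under anhydrous catalytic acid masks the aldehyde against the second organolithium, and without water the neighbouring amide cannot be lost as a lactone.

**Step 5**
Reactants: 6 N,N-diethyl-4-(dimethoxymethyl)-2,2-dimethyl-1,3-benzodioxole-5-carboxamide
Product: 9 N,N-diethyl-4-(dimethoxymethyl)-6-hydroxy-2,2-dimethyl-1,3-benzodioxole-5-carboxamide, via aryllithium 7 (not isolated), via lithium aryltrimethoxyborate 8 (not isolated)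
Conditions: s-BuLi, TMEDA, THF, −78 °C; B(OMe)3, −78 → 0 °C; 30% aq. H2O2, 0 °C
Reagents that add atoms: hydrogen peroxide, OO
Why: A second amide-directed ortho-metalation at the only position ortho to the amide, borylation and boronate oxidation (C–B to C–O) deliver the phenol.

**Step 6**
Reactants: 9 N,N-diethyl-4-(dimethoxymethyl)-6-hydroxy-2,2-dimethyl-1,3-benzodioxole-5-carboxamide; 10 N,N-dimethylmethyleneiminium iodide (Eschenmoser's salt)
Product: 11 N,N-diethyl-4-(dimethoxymethyl)-7-[(dimethylamino)methyl]-6-hydroxy-2,2-dimethyl-1,3-benzodioxole-5-carboxamide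
Conditions: K2CO3, CH2Cl2, 0 °C → rt
Reagents that add atoms: none
Why: Intermolecular phenolic Mannich reaction in which the electron-rich phenoxide attacks the preformed iminium ion at the single free ring position (ortho to OH), forging the C–C bond of the future CH2O group.

**Step 7**
Reactants: 11 N,N-diethyl-4-(dimethoxymethyl)-7-[(dimethylamino)methyl]-6-hydroxy-2,2-dimethyl-1,3-benzodioxole-5-carboxamide
Product: 13 N,N-diethyl-4-(dimethoxymethyl)-6-hydroxy-7-(methoxymethyl)-2,2-dimethyl-1,3-benzodioxole-5-carboxamide, via trimethylammonium iodide 12 (not isolated)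
Conditions: MeI, MeCN, rt; evaporate; NaOMe, MeOH, 50 °C
Reagents that add atoms: sodium methoxide, C[O-].[Na+]
Why: N-Quaternisation makes trimethylamine a leaving group, and methoxide then triggers elimination to an ortho-quinone methide that adds methanol (Mannich-base solvolysis) to give the benzyl methyl ether.

**Step 8**
Reactants: 13 N,N-diethyl-4-(dimethoxymethyl)-6-hydroxy-7-(methoxymethyl)-2,2-dimethyl-1,3-benzodioxole-5-carboxamide
Product: 14 N,N-diethyl-4-(dimethoxymethyl)-6-methoxy-7-(methoxymethyl)-2,2-dimethyl-1,3-benzodioxole-5-carboxamide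
Conditions: MeI, K2CO3, DMF, 40 °C
Reagents that add atoms: iodomethane, CI
Why: Williamson O-methylation of the hindered phenol, with acetal, ketal and amide all stable to base.

**Step 9**
Reactants: 14 N,N-diethyl-4-(dimethoxymethyl)-6-methoxy-7-(methoxymethyl)-2,2-dimethyl-1,3-benzodioxole-5-carboxamide
Product: 15 rac-4,5-dihydroxy-3,7-dimethoxy-6-(methoxymethyl)-2-benzofuran-1(3H)-one
Conditions: conc. HCl/MeOH (1:10), reflux, N2
Reagents that add atoms: water, O
Why: Acid methanolysis in which the oxocarbenium ion from the acetal is trapped by the amide oxygen and the iminium ether is hydrolysed (neighbouring-group-assisted amide cleavage) to the 3-methoxyphthalide while the ketal is cleaved, the new acetal centre forming as a racemate.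

**Step 10**
Reactants: 15 rac-4,5-dihydroxy-3,7-dimethoxy-6-(methoxymethyl)-2-benzofuran-1(3H)-one
Product: 16 rac-4-hydroxy-3,7-dimethoxy-6-(methoxymethyl)-5-(prop-2-en-1-yloxy)-2-benzofuran-1(3H)-one
Conditions: allyl bromide (1.05 equiv), NaHCO3, NaI (cat.), DMF, 40 °C
Reagents that add atoms: allyl bromide, C=CCBr
Why: Williamson etherification under weak base alkylates only the more acidic phenol, the one para to the lactone carbonyl (as with protocatechuates), leaving the 4-OH free for the diaryl ether.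

**Step 11**
Reactants: 17 3,5-difluorotoluene
Product: 19 2,6-difluoro-4-methylbenzaldehyde, via aryllithium 18 (not isolated)
Conditions: n-BuLi, THF, −78 °C; DMF, −78 °C → rt; H2O
Reagents that add atoms: N,N-dimethylformamide, CN(C)C=O
Why: Ortho-lithiation at the most acidic C–H, between the two fluorines, followed by formylation with DMF.

**Step 12**
Reactants: 19 2,6-difluoro-4-methylbenzaldehyde
Product: 20 2-fluoro-6-methoxy-4-methylbenzaldehyde
Conditions: NaOMe (1.05 equiv), MeOH, 0 → 40 °C
Reagents that add atoms: sodium methoxide, C[O-].[Na+]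
Why: SNAr of a fluoride ortho to the aldehyde, after which the new methoxy group deactivates the ring so the second fluoride stays.

**Step 13**
Reactants: 20 2-fluoro-6-methoxy-4-methylbenzaldehyde
Product: 21 3-bromo-2-fluoro-6-methoxy-4-methylbenzaldehyde
Conditions: NBS, CF3CO2H (cat.), MeCN, rt, dark
Reagents that add atoms: N-bromosuccinimide, O=C1CCC(=O)N1Br
Why: Electrophilic aromatic bromination para to the methoxy group (between F and CH3), the other free position being ortho to OMe and more hindered.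

**Step 14**
Reactants: 21 3-bromo-2-fluoro-6-methoxy-4-methylbenzaldehyde
Product: 22 2-bromo-4-(dimethoxymethyl)-3-fluoro-5-methoxy-1-methylbenzene
Conditions: HC(OMe)3, MeOH, TsOH·H2O (cat.), rt
Reagents that add atoms: trimethyl orthoformate, COC(OC)OC
Why: Acetalisation protects the aldehyde from butyllithium in the next step.

**Step 15**
Reactants: 22 2-bromo-4-(dimethoxymethyl)-3-fluoro-5-methoxy-1-methylbenzene
Product: 25 2-fluoro-3-formyl-4-methoxy-6-methylbenzoic acid, via aryllithium 23 (not isolated), via lithium carboxylate 24 (not isolated)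
Conditions: n-BuLi, THF, −78 °C; CO2 (g), −78 °C → rt; 2 M HCl, THF, rt
Reagents that add atoms: carbon dioxide, O=C=O; water, O
Why: Bromine–lithium exchange at −78 °C (the ortho-fluoroaryllithium is stable there), carboxylation with CO2 and acetal hydrolysis on acidic work-up.

**Step 16**
Reactants: 25 2-fluoro-3-formyl-4-methoxy-6-methylbenzoic acid
Product: 26 prop-2-en-1-yl 2-fluoro-3-formyl-4-methoxy-6-methylbenzoate
Conditions: allyl bromide, KHCO3, DMF, rt
Reagents that add atoms: allyl bromide, C=CCBr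
Why: SN2 O-alkylation of the carboxylate gives an ester that activates the fluoride and can later be removed without hydrolysis.

**Step 17**
Reactants: 16 rac-4-hydroxy-3,7-dimethoxy-6-(methoxymethyl)-5-(prop-2-en-1-yloxy)-2-benzofuran-1(3H)-one; 26 prop-2-en-1-yl 2-fluoro-3-formyl-4-methoxy-6-methylbenzoate
Product: 27 rac-prop-2-en-1-yl 3-formyl-2-{[3,7-dimethoxy-6-(methoxymethyl)-1-oxo-5-(prop-2-en-1-yloxy)-1,3-dihydro-2-benzofuran-4-yl]oxy}-4-methoxy-6-methylbenzoate
Conditions: K2CO3, DMF, 4 Å MS, 60 °C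
Reagents that add atoms: none
Why: SNAr in which the fluoride flanked by ortho-formyl and ortho-ester groups is displaced by the phenoxide through a doubly stabilised Meisenheimer complex, and making the ether before the ester avoids acyl migration on the catechol.

**Step 18**
Reactants: 27 rac-prop-2-en-1-yl 3-formyl-2-{[3,7-dimethoxy-6-(methoxymethyl)-1-oxo-5-(prop-2-en-1-yloxy)-1,3-dihydro-2-benzofuran-4-yl]oxy}-4-methoxy-6-methylbenzoate
Product: 28 rac-3-formyl-2-{[5-hydroxy-3,7-dimethoxy-6-(methoxymethyl)-1-oxo-1,3-dihydro-2-benzofuran-4-yl]oxy}-4-methoxy-6-methylbenzoic acid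
Conditions: Pd(PPh3)4 (5 mol %), sodium p-toluenesulfinate (TolSO2Na, 2.5 equiv), THF/MeOH, rt; then 1 M HCl
Reagents that add atoms: none
Why: Tsuji–Trost deallylation in which zerovalent palladium ionises the allyl ester and the allyl aryl ether and the sulfinate traps the allyl unit as a sulfone, with no amine or C–H acid present that could attack the aldehyde or the pseudo-ester.

**Step 19**
Reactants: 28 rac-3-formyl-2-{[5-hydroxy-3,7-dimethoxy-6-(methoxymethyl)-1-oxo-1,3-dihydro-2-benzofuran-4-yl]oxy}-4-methoxy-6-methylbenzoic acid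
Product: 29 rac-1,4,10-trimethoxy-5-(methoxymethyl)-8-methyl-3,7-dioxo-1,3-dihydro-7H-isobenzofuro[4,5-b][1,4]benzodioxepine-11-carbaldehyde
Conditions: DCC, 4-(dimethylamino)pyridine (cat.), CH2Cl2 (5 mM), 0 °C → rt
Reagents that add atoms: none
Why: Steglich-type lactonisation under high dilution closes the seven-membered depsidone ring between the only free phenol and the only carboxylic acid.

**Step 20**
Reactants: 29 rac-1,4,10-trimethoxy-5-(methoxymethyl)-8-methyl-3,7-dioxo-1,3-dihydro-7H-isobenzofuro[4,5-b][1,4]benzodioxepine-11-carbaldehyde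
Product: 31 rac-1,4,10-trihydroxy-5-(hydroxymethyl)-8-methyl-3,7-dioxo-1,3-dihydro-7H-isobenzofuro[4,5-b][1,4]benzodioxepine-11-carbaldehyde (rac-salazinic acid), via dichloride 30 (not isolated)
Conditions: BCl3 (8 equiv), CH2Cl2, −78 °C → rt; then THF/H2O, 45 °C
Reagents that add atoms: water, O
Why: Lewis-acid ether cleavage in which BCl3 removes the two aryl methyl ethers by chelation to their ortho carbonyl groups and turns the benzylic and acetal methyl ethers into chlorides that hydrolyse on warming with water, giving the lactol as a racemate.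

**Step 21**
Reactants: 31 rac-salazinic acid; 32 sodium hydrogen fumarate
Product: 34 (2E)-4-{[rac-11-formyl-1,4,10-trihydroxy-8-methyl-3,7-dioxo-1,3-dihydro-7H-isobenzofuro[4,5-b][1,4]benzodioxepin-5-yl]methoxy}-4-oxobut-2-enoic acid, via benzylic chloride 33 (not isolated)
Conditions: 37% aq. HCl/1,4-dioxane (1:1), rt; extract (EtOAc), evaporate; then 32 (5 equiv), NaI (10 mol %), DMF, 0 °C → rt
Reagents that add atoms: none
Why: The o-hydroxybenzylic alcohol alone ionises in concentrated HCl to the chloride, and carboxylate alkylation (SN2 or via the ortho-quinone methide) by the weakly basic hydrogen fumarate esterifies only this position without acylating the lactol or phenols, the E-alkene coming unchanged from the reagent.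

**Step 22**
Reactants: 34 racemic fumarate half-ester
Product: 35 (2E)-4-{[(1R)-11-formyl-1,4,10-trihydroxy-8-methyl-3,7-dioxo-1,3-dihydro-7H-isobenzofuro[4,5-b][1,4]benzodioxepin-5-yl]methoxy}-4-oxobut-2-enoic acid
Conditions: preparative chiral SFC, immobilised amylose tris(3,5-dimethylphenylcarbamate) phase, CO2/MeCN + 0.1% HCO2H, 10 °C; fractions evaporated cold
Reagents that add atoms: none
Why: Resolution by chiral chromatography sets the (R) lactol centre by physical separation under acidic, alcohol-free conditions where ring–chain tautomerism is slow.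

## Compound list

1 | methyl 3,4-dihydroxybenzoate | COC(=O)c1ccc(O)c(O)c1 | starting material
2 | methyl 2,2-dimethyl-1,3-benzodioxole-5-carboxylate | COC(=O)c1ccc2OC(C)(C)Oc2c1 | intermediate
3 | N,N-diethyl-2,2-dimethyl-1,3-benzodioxole-5-carboxamide | CCN(CC)C(=O)c1ccc2OC(C)(C)Oc2c1 | intermediate
4 | [5-(diethylcarbamoyl)-2,2-dimethyl-1,3-benzodioxol-4-yl]lithium | CCN(CC)C(=O)c1ccc2OC(C)(C)Oc2c1[Li] | intermediate (not isolated)
5 | N,N-diethyl-4-formyl-2,2-dimethyl-1,3-benzodioxole-5-carboxamide | CCN(CC)C(=O)c1ccc2OC(C)(C)Oc2c1C=O | intermediate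
6 | N,N-diethyl-4-(dimethoxymethyl)-2,2-dimethyl-1,3-benzodioxole-5-carboxamide | CCN(CC)C(=O)c1ccc2OC(C)(C)Oc2c1C(OC)OC | intermediate
7 | [6-(diethylcarbamoyl)-7-(dimethoxymethyl)-2,2-dimethyl-1,3-benzodioxol-5-yl]lithium | CCN(CC)C(=O)c1c([Li])cc2OC(C)(C)Oc2c1C(OC)OC | intermediate (not isolated)
8 | lithium [6-(diethylcarbamoyl)-7-(dimethoxymethyl)-2,2-dimethyl-1,3-benzodioxol-5-yl]trimethoxyborate | CCN(CC)C(=O)c1c([B-](OC)(OC)OC)cc2OC(C)(C)Oc2c1C(OC)OC.[Li+] | intermediate (not isolated)
9 | N,N-diethyl-4-(dimethoxymethyl)-6-hydroxy-2,2-dimethyl-1,3-benzodioxole-5-carboxamide | CCN(CC)C(=O)c1c(O)cc2OC(C)(C)Oc2c1C(OC)OC | intermediate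
10 | N,N-dimethylmethyleneiminium iodide (Eschenmoser's salt) | C=[N+](C)C.[I-] | starting material
11 | N,N-diethyl-4-(dimethoxymethyl)-7-[(dimethylamino)methyl]-6-hydroxy-2,2-dimethyl-1,3-benzodioxole-5-carboxamide | CCN(CC)C(=O)c1c(O)c(CN(C)C)c2OC(C)(C)Oc2c1C(OC)OC | intermediate
12 | {[6-(diethylcarbamoyl)-7-(dimethoxymethyl)-5-hydroxy-2,2-dimethyl-1,3-benzodioxol-4-yl]methyl}trimethylammonium iodide | CCN(CC)C(=O)c1c(O)c(C[N+](C)(C)C)c2OC(C)(C)Oc2c1C(OC)OC.[I-] | intermediate (not isolated)
13 | N,N-diethyl-4-(dimethoxymethyl)-6-hydroxy-7-(methoxymethyl)-2,2-dimethyl-1,3-benzodioxole-5-carboxamide | CCN(CC)C(=O)c1c(O)c(COC)c2OC(C)(C)Oc2c1C(OC)OC | intermediate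
14 | N,N-diethyl-4-(dimethoxymethyl)-6-methoxy-7-(methoxymethyl)-2,2-dimethyl-1,3-benzodioxole-5-carboxamide | CCN(CC)C(=O)c1c(OC)c(COC)c2OC(C)(C)Oc2c1C(OC)OC | intermediate
15 | rac-4,5-dihydroxy-3,7-dimethoxy-6-(methoxymethyl)-2-benzofuran-1(3H)-one | COCc1c(O)c(O)c2C(OC)OC(=O)c2c1OC | intermediate
16 | rac-4-hydroxy-3,7-dimethoxy-6-(methoxymethyl)-5-(prop-2-en-1-yloxy)-2-benzofuran-1(3H)-one | C=CCOc1c(O)c2C(OC)OC(=O)c2c(OC)c1COC | intermediate
17 | 3,5-difluorotoluene | Cc1cc(F)cc(F)c1 | starting material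
18 | (2,6-difluoro-4-methylphenyl)lithium | Cc1cc(F)c([Li])c(F)c1 | intermediate (not isolated)
19 | 2,6-difluoro-4-methylbenzaldehyde | Cc1cc(F)c(C=O)c(F)c1 | intermediate
20 | 2-fluoro-6-methoxy-4-methylbenzaldehyde | COc1cc(C)cc(F)c1C=O | intermediate
21 | 3-bromo-2-fluoro-6-methoxy-4-methylbenzaldehyde | COc1cc(C)c(Br)c(F)c1C=O | intermediate
22 | 2-bromo-4-(dimethoxymethyl)-3-fluoro-5-methoxy-1-methylbenzene | COc1cc(C)c(Br)c(F)c1C(OC)OC | intermediate
23 | [3-(dimethoxymethyl)-2-fluoro-4-methoxy-6-methylphenyl]lithium | COc1cc(C)c([Li])c(F)c1C(OC)OC | intermediate (not isolated)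
24 | lithium 3-(dimethoxymethyl)-2-fluoro-4-methoxy-6-methylbenzoate | COc1cc(C)c(C(=O)[O-])c(F)c1C(OC)OC.[Li+] | intermediate (not isolated)
25 | 2-fluoro-3-formyl-4-methoxy-6-methylbenzoic acid | COc1cc(C)c(C(=O)O)c(F)c1C=O | intermediate
26 | prop-2-en-1-yl 2-fluoro-3-formyl-4-methoxy-6-methylbenzoate | C=CCOC(=O)c1c(C)cc(OC)c(C=O)c1F | intermediate
27 | rac-prop-2-en-1-yl 3-formyl-2-{[3,7-dimethoxy-6-(methoxymethyl)-1-oxo-5-(prop-2-en-1-yloxy)-1,3-dihydro-2-benzofuran-4-yl]oxy}-4-methoxy-6-methylbenzoate | C=CCOC(=O)c1c(C)cc(OC)c(C=O)c1Oc1c(OCC=C)c(COC)c(OC)c2C(=O)OC(OC)c12 | intermediate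
28 | rac-3-formyl-2-{[5-hydroxy-3,7-dimethoxy-6-(methoxymethyl)-1-oxo-1,3-dihydro-2-benzofuran-4-yl]oxy}-4-methoxy-6-methylbenzoic acid | OC(=O)c1c(C)cc(OC)c(C=O)c1Oc1c(O)c(COC)c(OC)c2C(=O)OC(OC)c12 | intermediate
29 | rac-1,4,10-trimethoxy-5-(methoxymethyl)-8-methyl-3,7-dioxo-1,3-dihydro-7H-isobenzofuro[4,5-b][1,4]benzodioxepine-11-carbaldehyde | Cc1cc(OC)c(C=O)c2c1C(=O)Oc1c(COC)c(OC)c3c(c1O2)C(OC)OC3=O | intermediate
30 | rac-1-chloro-5-(chloromethyl)-4,10-dihydroxy-8-methyl-3,7-dioxo-1,3-dihydro-7H-isobenzofuro[4,5-b][1,4]benzodioxepine-11-carbaldehyde | Cc1cc(O)c(C=O)c2c1C(=O)Oc1c(CCl)c(O)c3c(c1O2)C(Cl)OC3=O | intermediate (not isolated)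
31 | rac-1,4,10-trihydroxy-5-(hydroxymethyl)-8-methyl-3,7-dioxo-1,3-dihydro-7H-isobenzofuro[4,5-b][1,4]benzodioxepine-11-carbaldehyde (rac-salazinic acid) | Cc1cc(O)c(C=O)c2c1C(=O)Oc1c(CO)c(O)c3c(c1O2)C(O)OC3=O | intermediate
32 | sodium hydrogen fumarate | OC(=O)/C=C/C(=O)[O-].[Na+] | starting material
33 | rac-5-(chloromethyl)-1,4,10-trihydroxy-8-methyl-3,7-dioxo-1,3-dihydro-7H-isobenzofuro[4,5-b][1,4]benzodioxepine-11-carbaldehyde | Cc1cc(O)c(C=O)c2c1C(=O)Oc1c(CCl)c(O)c3c(c1O2)C(O)OC3=O | intermediate (not isolated)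
34 | (2E)-4-{[rac-11-formyl-1,4,10-trihydroxy-8-methyl-3,7-dioxo-1,3-dihydro-7H-isobenzofuro[4,5-b][1,4]benzodioxepin-5-yl]methoxy}-4-oxobut-2-enoic acid | Cc1cc(O)c(C=O)c2c1C(=O)Oc1c(COC(=O)/C=C/C(=O)O)c(O)c3c(c1O2)C(O)OC3=O | intermediate
35 | (2E)-4-{[(1R)-11-formyl-1,4,10-trihydroxy-8-methyl-3,7-dioxo-1,3-dihydro-7H-isobenzofuro[4,5-b][1,4]benzodioxepin-5-yl]methoxy}-4-oxobut-2-enoic acid | Cc1cc(O)c(C=O)c2c1C(=O)Oc1c(COC(=O)/C=C/C(=O)O)c(O)c3c(c1O2)[C@H](O)OC3=O | target

## Step count and risks

Total step count: 22. Longest linear sequence: 16 steps (steps 1–10, then 17–22); the ring A branch (steps 11–16) is 6 steps.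

Three steps most likely to fail:

**Step 13 (regiochemistry of the bromination).** If bromination also goes ortho to the methoxy group, the fallback sets out from 20 and comes back at 25. Aldehyde 20 is acetalised (HC(OMe)3, MeOH, TsOH·H2O cat.) to 2-(dimethoxymethyl)-1-fluoro-3-methoxy-5-methylbenzene F1. F1 is deprotonated next to fluorine with s-BuLi/PMDTA in THF at −78 °C, which gives aryllithium 23 directly, without any halogenation. The CO2 quench and acidic work-up of step 15 then deliver 25.

**Step 17 (intermolecular SNAr between two di-ortho-substituted partners).** If the coupling stalls, the fallback sets out from 15 and 25 and comes back at 29. Acid 25 is converted with (COCl)2 and catalytic DMF in CH2Cl2 into 2-fluoro-3-formyl-4-methoxy-6-methylbenzoyl chloride F2. F2 acylates the more acidic 5-OH of catechol 15 (2,6-lutidine, 4-(dimethylamino)pyridine cat., CH2Cl2, −40 °C) to give the depside rac-4-hydroxy-3,7-dimethoxy-6-(methoxymethyl)-1-oxo-1,3-dihydro-2-benzofuran-5-yl 2-fluoro-3-formyl-4-methoxy-6-methylbenzoate F3. Cs2CO3 in MeCN at rt then closes the diaryl ether by intramolecular SNAr (seven-membered ring) to give 29. This ester-first order makes 16, 26, 27 and 28 unnecessary, so it also removes the regioselective allylation of step 10. The ring closure must outrun acyl migration between the catechol oxygens, so the regiochemistry of 29 has to be confirmed by HMBC.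

**Step 21 (chemoselective fumarate installation).** If the benzylic chloride cannot be made or alkylates poorly, the fallback sets out from 31 and comes back at 34 by acylation instead of alkylation. Maleic anhydride (1.2 equiv), pyridine and 4-(dimethylamino)pyridine (cat.) in CH2Cl2 at 0 °C acylate the primary benzylic alcohol to the maleate half-ester (2Z)-4-{[rac-11-formyl-1,4,10-trihydroxy-8-methyl-3,7-dioxo-1,3-dihydro-7H-isobenzofuro[4,5-b][1,4]benzodioxepin-5-yl]methoxy}-4-oxobut-2-enoic acid F4. Any acyl group on the lactol oxygen is an acylal and falls off on aqueous work-up. I2 (5 mol %) in MeCN under visible light then isomerises the Z-alkene of F4 to the E-alkene, giving 34.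

## Further compounds

F1 | step 13 | 2-(dimethoxymethyl)-1-fluoro-3-methoxy-5-methylbenzene | COc1cc(C)cc(F)c1C(OC)OC
F2 | step 17 | 2-fluoro-3-formyl-4-methoxy-6-methylbenzoyl chloride | COc1cc(C)c(C(=O)Cl)c(F)c1C=O
F3 | step 17 | rac-4-hydroxy-3,7-dimethoxy-6-(methoxymethyl)-1-oxo-1,3-dihydro-2-benzofuran-5-yl 2-fluoro-3-formyl-4-methoxy-6-methylbenzoate | COc1cc(C)c(C(=O)Oc2c(O)c3C(OC)OC(=O)c3c(OC)c2COC)c(F)c1C=O
F4 | step 21 | (2Z)-4-{[rac-11-formyl-1,4,10-trihydroxy-8-methyl-3,7-dioxo-1,3-dihydro-7H-isobenzofuro[4,5-b][1,4]benzodioxepin-5-yl]methoxy}-4-oxobut-2-enoic acid | Cc1cc(O)c(C=O)c2c1C(=O)Oc1c(COC(=O)/C=C\C(=O)O)c(O)c3c(c1O2)C(O)OC3=O
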